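**Plan** (carotenoid numbering: ring = C2–C3–C4–C5–C6, isopropenyl = C1/C16/C17 on C2, carbinol = C5, chain starts at C7)
1. Cuts, in order: C11=C12 (Wittig, ring C15 phosphonium salt + acyclic C25 aldehyde), C11'=C12' (Wittig, acyclic C15 salt + C10 dialdehyde), C8–C9 (acetylide + methyl vinyl ketone), and last the ring bond C2–C6.
2. Enabling feature: the cyclopentane C2–C6 carries isopropenyl on C2, a tertiary carbinol at C5 and the chain on C6 between them. This is what remains when a 5,6-epoxide of an open geranyl-type end ionises at C6, the C1=C2 olefin closes C2–C6 and C16 loses a proton, as the skeleton is thought to arise from lycopene 5,6-epoxide.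
3. In the precursor a Co2(CO)6-complexed C7≡C8 alkyne takes the cation-stabilising role of the polyene; it is removed after ring closure and the alkyne later becomes the E-olefin C7=C8.
4. Forward: geraniol → epoxy alcohol → epoxy alkyne → cobalt complex → cyclopentane (the only ring) → free alkyne → C15 dienyl phosphonium salt → Wittig union with the C25 aldehyde built from pseudoionone and the C10 dialdehyde.
5. Stereochemistry: C5 from the Katsuki–Sharpless epoxidation; C6 by retention at the cobalt-stabilised carbon and C2 by the ring-closure transition state; E-olefins from E starting materials, trans-hydroalumination and thermal equilibration after each Wittig step.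

Key step: step 5

Assumption: pseudoionone is used as its (3E,5E) isomer and the C10 dialdehyde as its all-E isomer, both bought; the side-chain carbinol centre made in step 7 is carried as both epimers because it becomes sp2 in step 9.

**Step 1**
Reactants: 1 geraniol
Product: 2 [(2S,3S)-3-methyl-3-(4-methylpent-3-en-1-yl)oxiran-2-yl]methanol
Conditions: Ti(OiPr)4 (5 mol%), L-(+)-diethyl tartrate (7 mol%), t-BuOOH, 4 Å MS, CH2Cl2, −20 °C
Reagents that add atoms: tert-butyl hydroperoxide, CC(C)(C)OO
Why: Katsuki–Sharpless asymmetric epoxidation; the titanium tartrate epoxidises only the allylic olefin and with L-(+)-tartrate should give the (2S,3S)-oxirane, which fixes C5 of the target and the relay centre at C6.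

**Step 2**
Reactants: 2 epoxy alcohol
Product: 3 (2R,3S)-3-methyl-3-(4-methylpent-3-en-1-yl)oxirane-2-carbaldehyde
Conditions: TEMPO (2,2,6,6-tetramethylpiperidin-1-oxyl, 10 mol%), PhI(OAc)2 (1.1 equiv), CH2Cl2, rt
Reagents that add atoms: none
Why: Oxoammonium (TEMPO) oxidation of the primary alcohol to the aldehyde, mild enough for the oxirane and the trisubstituted olefin; no bond at a stereocentre is touched (the descriptor at C2 changes by priority only).

**Step 3**
Reactants: 3 epoxy aldehyde
Product: 4 (2S,3S)-3-ethynyl-2-methyl-2-(4-methylpent-3-en-1-yl)oxirane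
Conditions: dimethyl (1-diazo-2-oxopropyl)phosphonate, K2CO3, MeOH, 0 °C → rt
Reagents that add atoms: dimethyl (1-diazo-2-oxopropyl)phosphonate (Ohira–Bestmann reagent), CC(=O)C(=[N+]=[N-])P(=O)(OC)OC
Why: Seyferth–Gilbert homologation in the Ohira–Bestmann form turns the formyl group into a terminal alkyne under weak base; the oxirane carbon cannot enolise, so both centres should be kept.

**Step 4**
Reactants: 4 epoxy alkyne
Product: 5 hexacarbonyl dicobalt complex of 4 (alkyne bridging the Co–Co bond)
Conditions: Co2(CO)8 (1.05 equiv), CH2Cl2, rt; short silica filtration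
Reagents that add atoms: dicobalt octacarbonyl Co2(CO)8, O=C=[Co](=C=O)(=C=O)(=C=O)[Co](=C=O)(=C=O)(=C=O)=C=O
Why: Alkyne complexation by ligand exchange (two CO lost) gives the C2Co2 cluster needed for a Nicholas-type ionisation; oxirane and olefin do not bind.

**Step 5**
Reactants: 5 cobalt complex of the epoxy alkyne
Product: 7 hexacarbonyl dicobalt complex of (1S,2S,3S)-2-ethynyl-1-methyl-3-(prop-1-en-2-yl)cyclopentan-1-ol, via cobalt-stabilised C6 cation 6 (not isolated)
Conditions: BF3·OEt2 (20 mol%), CH2Cl2, −78 → −40 °C; aq NaHCO3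
Reagents that add atoms: none
Why: Proposed new method: BF3 binds the oxirane oxygen and the C6–O bond ionises with help from cobalt to a (propargyl)Co2(CO)6 cation (the cluster does at C6 what the polyene does in the natural epoxide rearrangement), the C1=C2 olefin closes C2–C6 in a 5-exo-trig cation–olefin cyclisation, and the exocyclic C1 cation loses a C16 proton to give the isopropenyl group and return the acid. The closest known reaction types are the intramolecular Nicholas reaction with trisubstituted olefin nucleophiles and the BF3-catalysed propargylic opening of alkynyl-oxirane Co2(CO)6 complexes by tethered hydroxyl groups, with epoxide-initiated polyene cyclisation as the parent. C5 keeps the configuration from step 1 because its C–O bond is never broken. C6 should be set by net retention (cobalt leaves anti to oxygen, the olefin enters anti to cobalt), which from the E-derived (2S,3S)-oxirane puts the alkynyl group cis to the C5 oxygen; C2 is set in the envelope transition state, where the CMe2 terminus turns away from the bulky cluster and ends trans to C7. The step needs ionisation at C6 and not at tertiary C5 (secured by the cobalt cluster), 5-exo over 6-endo closure (tertiary against secondary cation), and proton loss in place of ether formation (the C5 oxygen is trans to C1 and cannot reach it).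

**Step 6**
Reactants: 7 cyclised cobalt complex
Product: 8 (1S,2S,3S)-2-ethynyl-1-methyl-3-(prop-1-en-2-yl)cyclopentan-1-ol
Conditions: Fe(NO3)3·9H2O (4–5 equiv), EtOH, 0 °C → rt
Reagents that add atoms: none
Why: Oxidative demetallation, the standard end of a Nicholas sequence, frees the terminal alkyne and should leave the tertiary carbinol and the isopropenyl group untouched.

**Step 7**
Reactants: 8 ring alkyne; 9 methyl vinyl ketone
Product: 11 (1S,2S,3S)-2-(3-hydroxy-3-methylpent-4-en-1-yn-1-yl)-1-methyl-3-(prop-1-en-2-yl)cyclopentan-1-ol (both epimers at the new carbinol carbon), via dilithium alkoxide acetylide 10 (not isolated)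
Conditions: n-BuLi (2.1 equiv), THF, −78 → 0 °C; then 9, −78 °C; H2O
Reagents that add atoms: none
Why: Alkynylation of a ketone: the lithium acetylide adds 1,2 to the carbonyl of methyl vinyl ketone at low temperature and forms the C8–C9 bond with C19 and the C10=C11 vinyl group in place.

**Step 8**
Reactants: 11 ynediol
Product: 12 (1S,2R,3S)-2-[(1E)-3-hydroxy-3-methylpenta-1,4-dien-1-yl]-1-methyl-3-(prop-1-en-2-yl)cyclopentan-1-ol
Conditions: LiAlH4 (3 equiv), THF, 0 → 50 °C; aq NaOH work-up
Reagents that add atoms: none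
Why: Hydroxyl-directed trans-hydroalumination of the propargylic alkoxide and protonolysis (LiAlH4 reduction of propargylic alcohols) should give only the E-olefin C7=C8; isolated olefins are not reduced.

**Step 9**
Reactants: 12 dienediol
Product: 13 [(2E,4E)-5-[(1R,2S,5S)-2-hydroxy-2-methyl-5-(prop-1-en-2-yl)cyclopentyl]-3-methylpenta-2,4-dien-1-yl]triphenylphosphonium bromide
Conditions: PPh3·HBr (1.05 equiv), MeOH, rt; crystallisation
Reagents that add atoms: triphenylphosphine hydrobromide, [Br-].c1ccccc1[PH+](c1ccccc1)c1ccccc1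
Why: The doubly allylic tertiary carbinol ionises to a pentadienyl cation that PPh3 captures at the primary terminus (SN1 with allylic transposition, the classical route from vinyl carbinols to allylic Wittig salts), giving mainly E C9=C10, and the 2E salt is purified by crystallisation; the isolated C5 carbinol should not ionise.

**Step 10**
Reactants: 14 (3E,5E)-pseudoionone
Product: 15 (4E,6E)-3,7,11-trimethyldodeca-1,4,6,10-tetraen-3-ol
Conditions: vinylmagnesium bromide, THF, 0 °C; H2O
Reagents that add atoms: vinylmagnesium bromide, C=C[Mg]Br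
Why: Grignard 1,2-addition to the dienone carbonyl gives the tertiary vinyl carbinol.

**Step 11**
Reactants: 15 vinyl carbinol
Product: 16 [(2E,4E,6E)-3,7,11-trimethyldodeca-2,4,6,10-tetraen-1-yl]triphenylphosphonium bromide
Conditions: PPh3·HBr, MeOH, rt; crystallisation
Reagents that add atoms: triphenylphosphine hydrobromide, [Br-].c1ccccc1[PH+](c1ccccc1)c1ccccc1
Why: Same SN1 phosphonium salt formation with allylic transposition as in step 9, here on the acyclic end.

**Step 12**
Reactants: 16 acyclic C15 salt; 17 (2E,4E,6E)-2,7-dimethylocta-2,4,6-trienedial (3 equiv)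
Product: 20 (2E,4E,6E,8E,10E,12E,14E)-2,7,11,15,19-pentamethylicosa-2,4,6,8,10,12,14,18-octaenal, via acyclic C15 ylide 18 (not isolated), via 8Z isomer 19 (not isolated)
Conditions: NaOMe (1.1 equiv, slow addition), CH2Cl2/MeOH, 0 °C → rt; then heptane, 90 °C, dark, argon
Reagents that add atoms: none
Why: Wittig olefination of one formyl group of the symmetrical dialdehyde (the excess suppresses double reaction) forms C11'=C12', and heating should equilibrate the Z part of the new olefin to E.

**Step 13**
Reactants: 13 ring C15 salt; 20 C25 aldehyde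
Product: 23 (1S,2R,3S)-1-methyl-2-[(1E,3E,5E,7E,9E,11E,13E,15E,17E,19E)-3,7,12,16,20,24-hexamethylpentacosa-1,3,5,7,9,11,13,15,17,19,23-undecaen-1-yl]-3-(prop-1-en-2-yl)cyclopentan-1-ol (target), via ring C15 ylide 21 (not isolated), via 11Z isomer 22 (not isolated)
Conditions: NaOMe, CH2Cl2/MeOH, 0 °C → rt; then heptane, reflux, dark, argon; crystallisation
Reagents that add atoms: none
Why: Wittig olefination joins C11=C12 (the free tertiary hydroxyl is tolerated, as in hydroxylated carotenoid end groups), and thermal isomerisation should convert the hindered 11Z isomer into the all-E polyene without touching the three ring centres.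

**Compound list**
1 | geraniol, (2E)-3,7-dimethylocta-2,6-dien-1-ol | CC(C)=CCC/C(C)=C/CO | starting material
2 | [(2S,3S)-3-methyl-3-(4-methylpent-3-en-1-yl)oxiran-2-yl]methanol | OC[C@@H]1O[C@@]1(C)CCC=C(C)C | intermediate
3 | (2R,3S)-3-methyl-3-(4-methylpent-3-en-1-yl)oxirane-2-carbaldehyde | O=C[C@@H]1O[C@@]1(C)CCC=C(C)C | intermediate
4 | (2S,3S)-3-ethynyl-2-methyl-2-(4-methylpent-3-en-1-yl)oxirane | C#C[C@@H]1O[C@@]1(C)CCC=C(C)C | intermediate
5 | hexacarbonyl dicobalt complex of 4 | CC(C)=CCC[C@]1(C)O[C@H]1C23[CH]4[Co]2(=C=O)(=C=O)(=C=O)[Co]34(=C=O)(=C=O)=C=O | intermediate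
6 | cobalt-stabilised C6 propargylic cation carrying C5–O–BF3 (zwitterion) | CC(C)=CCC[C@](C)(O[B-](F)(F)F)[CH+]C12[CH]3[Co]1(=C=O)(=C=O)(=C=O)[Co]23(=C=O)(=C=O)=C=O | intermediate (not isolated)
7 | hexacarbonyl dicobalt complex of 8 | C=C(C)[C@H]1CC[C@](C)(O)[C@@H]1C23[CH]4[Co]2(=C=O)(=C=O)(=C=O)[Co]34(=C=O)(=C=O)=C=O | intermediate
8 | (1S,2S,3S)-2-ethynyl-1-methyl-3-(prop-1-en-2-yl)cyclopentan-1-ol | C=C(C)[C@H]1CC[C@](C)(O)[C@@H]1C#C | intermediate
9 | methyl vinyl ketone (but-3-en-2-one) | C=CC(C)=O | starting material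
10 | dilithium alkoxide acetylide of 8 | C=C(C)[C@H]1CC[C@](C)(O[Li])[C@@H]1C#C[Li] | intermediate (not isolated)
11 | (1S,2S,3S)-2-(3-hydroxy-3-methylpent-4-en-1-yn-1-yl)-1-methyl-3-(prop-1-en-2-yl)cyclopentan-1-ol, both side-chain epimers | C=C(C)[C@H]1CC[C@](C)(O)[C@@H]1C#CC(C)(O)C=C | intermediate
12 | (1S,2R,3S)-2-[(1E)-3-hydroxy-3-methylpenta-1,4-dien-1-yl]-1-methyl-3-(prop-1-en-2-yl)cyclopentan-1-ol, both side-chain epimers | C=C(C)[C@H]1CC[C@](C)(O)[C@@H]1/C=C/C(C)(O)C=C | intermediate
13 | [(2E,4E)-5-[(1R,2S,5S)-2-hydroxy-2-methyl-5-(prop-1-en-2-yl)cyclopentyl]-3-methylpenta-2,4-dien-1-yl]triphenylphosphonium bromide | C=C(C)[C@H]1CC[C@](C)(O)[C@@H]1/C=C/C(C)=C/C[P+](c1ccccc1)(c1ccccc1)c1ccccc1.[Br-] | intermediate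
14 | (3E,5E)-pseudoionone, (3E,5E)-6,10-dimethylundeca-3,5,9-trien-2-one | CC(C)=CCC/C(C)=C/C=C/C(C)=O | starting material
15 | (4E,6E)-3,7,11-trimethyldodeca-1,4,6,10-tetraen-3-ol (racemic) | CC(C)=CCC/C(C)=C/C=C/C(C)(O)C=C | intermediate
16 | [(2E,4E,6E)-3,7,11-trimethyldodeca-2,4,6,10-tetraen-1-yl]triphenylphosphonium bromide | CC(C)=CCC/C(C)=C/C=C/C(C)=C/C[P+](c1ccccc1)(c1ccccc1)c1ccccc1.[Br-] | intermediate
17 | (2E,4E,6E)-2,7-dimethylocta-2,4,6-trienedial | O=C/C(C)=C/C=C/C=C(C)/C=O | starting material
18 | ylide of 16 | CC(C)=CCC/C(C)=C/C=C/C(C)=C/[CH-][P+](c1ccccc1)(c1ccccc1)c1ccccc1 | intermediate (not isolated)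
19 | (8Z)-isomer of 20 | O=C/C(C)=C/C=C/C=C(C)/C=C\C=C(C)\C=C\C=C(/C)CCC=C(C)C | intermediate (not isolated)
20 | (2E,4E,6E,8E,10E,12E,14E)-2,7,11,15,19-pentamethylicosa-2,4,6,8,10,12,14,18-octaenal | O=C/C(C)=C/C=C/C=C(C)/C=C/C=C(C)/C=C/C=C(\C)CCC=C(C)C | intermediate
21 | ylide of 13 | C=C(C)[C@H]1CC[C@](C)(O)[C@@H]1/C=C/C(C)=C/[CH-][P+](c1ccccc1)(c1ccccc1)c1ccccc1 | intermediate (not isolated)
22 | (11Z)-isomer of 23 (carotenoid numbering) | C=C(C)[C@H]1CC[C@](C)(O)[C@@H]1/C=C/C(C)=C/C=C\C(C)=C\C=C\C=C(C)\C=C\C=C(C)\C=C\C=C(/C)CCC=C(C)C | intermediate (not isolated)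
23 | (2S,5S,6R)-1,16-didehydro-2,6-cyclolycopen-5-ol; (1S,2R,3S)-1-methyl-2-[(all-E)-3,7,12,16,20,24-hexamethylpentacosa-1,3,5,7,9,11,13,15,17,19,23-undecaen-1-yl]-3-(prop-1-en-2-yl)cyclopentan-1-ol | C=C(C)[C@H]1CC[C@](C)(O)[C@@H]1/C=C/C(C)=C/C=C/C(C)=C/C=C/C=C(C)/C=C/C=C(C)/C=C/C=C(\C)CCC=C(C)C | target

**Step count and risks**
Total steps: 13. Longest linear sequence: 10 (steps 1–9 and 13).

Steps most likely to fail:

1. Step 5 (proposed new method). The cobalt-stabilised cation may lose facial fidelity before the olefin attacks, so that C6 forms as a mixture. The C1 cation may be captured by fluoride or lose a ring proton instead of a methyl proton. A 1,2-shift from C5 may compete with ring closure. The fallback uses known chemistry and builds the ring by a chiral-pool aldol closure of C5–C6. It sets out from none of the numbered compounds: it replaces 1–8 and begins with a new bought material; it comes back to the route at compound 12. (4S)-Limonene 1,2-oxide F1 is cleaved with H5IO6 in THF/H2O to (3S)-6-oxo-3-(prop-1-en-2-yl)heptanal F2, which already carries C2. Intramolecular aldol addition of the aldehyde enolate to the methyl ketone under equilibrating conditions (catalytic KOH, MeOH, 0 °C, stopped before dehydration) should favour (1R,2S,5S)-2-hydroxy-2-methyl-5-(prop-1-en-2-yl)cyclopentane-1-carbaldehyde F3, the isomer with formyl trans to both the isopropenyl and the C5 methyl group. Wittig reaction with Ph3P=CHC(O)CH3 gives (3E)-4-[(1R,2S,5S)-2-hydroxy-2-methyl-5-(prop-1-en-2-yl)cyclopentyl]but-3-en-2-one F4, and vinylmagnesium bromide adds 1,2 to give 12.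

2. Step 9. After ionisation, capture by PPh3 competes with intramolecular capture of the pentadienyl cation by the C5 hydroxyl, with loss of the C6 proton (which would erase that centre), and with acid addition to the isopropenyl group. The fallback sets out from 8 and comes back at 13, making the salt by SN2 on a primary allylic bromide under neutral conditions. Hydrozirconation of 8 with Cp2Zr(H)Cl (2.2 equiv) and iodinolysis give (1S,2S,3S)-2-[(E)-2-iodoethenyl]-1-methyl-3-(prop-1-en-2-yl)cyclopentan-1-ol F5. Stille coupling (PdCl2(MeCN)2, DMF) with (2E)-3-(tributylstannyl)but-2-en-1-ol F6, made from but-2-yn-1-ol by stannylcupration, gives (2E,4E)-5-[(1R,2S,5S)-2-hydroxy-2-methyl-5-(prop-1-en-2-yl)cyclopentyl]-3-methylpenta-2,4-dien-1-ol F7. Appel bromination (CBr4, PPh3, −20 °C) gives (1S,2R,3S)-2-[(1E,3E)-5-bromo-3-methylpenta-1,3-dien-1-yl]-1-methyl-3-(prop-1-en-2-yl)cyclopentan-1-ol F8, and PPh3 in ethyl acetate gives 13.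

3. Step 7. Enolisation or anionic polymerisation of methyl vinyl ketone, or conjugate addition, may outrun 1,2-addition of the dianion. The fallback sets out from 8 and comes back at 12, with the ring fragment as a vinyl-metal nucleophile toward an acyl electrophile. Hydrostannation of 8 (Bu3SnH, PdCl2(PPh3)2 cat.) gives (1S,2S,3S)-1-methyl-3-(prop-1-en-2-yl)-2-[(E)-2-(tributylstannyl)ethenyl]cyclopentan-1-ol F9. Stille acylation with acetyl chloride gives the enone F4 of the first fallback, and vinylmagnesium bromide converts it into 12.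

**Further compounds**
F1 | step 5 | (4S)-limonene 1,2-oxide (cis/trans mixture) | CC(=C)[C@H]1CCC2(C)OC2C1
F2 | step 5 | (3S)-6-oxo-3-(prop-1-en-2-yl)heptanal | CC(=C)[C@H](CC=O)CCC(C)=O
F3 | step 5 | (1R,2S,5S)-2-hydroxy-2-methyl-5-(prop-1-en-2-yl)cyclopentane-1-carbaldehyde | C=C(C)[C@H]1CC[C@](C)(O)[C@@H]1C=O
F4 | step 5 | (3E)-4-[(1R,2S,5S)-2-hydroxy-2-methyl-5-(prop-1-en-2-yl)cyclopentyl]but-3-en-2-one | C=C(C)[C@H]1CC[C@](C)(O)[C@@H]1/C=C/C(C)=O
F5 | step 9 | (1S,2S,3S)-2-[(E)-2-iodoethenyl]-1-methyl-3-(prop-1-en-2-yl)cyclopentan-1-ol | C=C(C)[C@H]1CC[C@](C)(O)[C@@H]1/C=C/I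
F6 | step 9 | (2E)-3-(tributylstannyl)but-2-en-1-ol | CCCC[Sn](CCCC)(CCCC)/C(C)=C/CO
F7 | step 9 | (2E,4E)-5-[(1R,2S,5S)-2-hydroxy-2-methyl-5-(prop-1-en-2-yl)cyclopentyl]-3-methylpenta-2,4-dien-1-ol | C=C(C)[C@H]1CC[C@](C)(O)[C@@H]1/C=C/C(C)=C/CO
F8 | step 9 | (1S,2R,3S)-2-[(1E,3E)-5-bromo-3-methylpenta-1,3-dien-1-yl]-1-methyl-3-(prop-1-en-2-yl)cyclopentan-1-ol | C=C(C)[C@H]1CC[C@](C)(O)[C@@H]1/C=C/C(C)=C/CBr
F9 | step 7 | (1S,2S,3S)-1-methyl-3-(prop-1-en-2-yl)-2-[(E)-2-(tributylstannyl)ethenyl]cyclopentan-1-ol | C=C(C)[C@H]1CC[C@](C)(O)[C@@H]1/C=C/[Sn](CCCC)(CCCC)CCCC
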